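The synthesis rests on cutting the C4a'–C4' bond of the ring B chroman, which leads back to an aryl 2-methylbut-3-yn-2-yl ether. The feature used is that ring B is para-substituted. Its two carbons ortho to O1' are equivalent, so a gold-catalysed 6-endo-dig hydroarylation can give only one 2,2-dimethyl-2H-chromene. In one operation it forms C4a'–C4' and closes the pyran ring, leaving O1'–C2' untouched. The precursor is the complete dihydrochalcone with the ring A chroman in place and its 5- and 7-hydroxyls masked as MOM ethers. The masking is needed because C8 of ring A is activated by three oxygens and the two hydroxyls cannot both be chelated. Hydrogenation and acetal cleavage finish the synthesis.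

Key step: step 6

Assumption: primed locants (O1', C2', C3', C4', C4a', C8a') denote the ring B pyran and unprimed locants the ring A chroman; the target has no stereocentre, so the only descriptor in the route is the E alkene of the chalcone intermediate.

Design remark: in a free 6-acyl-5,7-dihydroxychroman one hydroxyl is always outside the hydrogen bond to the ketone and is more acidic than the ring B phenol. C8 is meta to the acyl carbon but ortho or para to O1, 7-O and 5-O. Ring A is therefore carried as its bis-MOM ether, and ring B is attached so that its phenol is the only free one at the etherification.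

Step 1
Reactants: 1 2',4',6'-trihydroxyacetophenone; 2 2-methylbut-3-en-2-ol
Product: 4 1-(5,7-dihydroxy-2,2-dimethylchroman-6-yl)ethan-1-one, via C-prenyl ketone 3 (not isolated)
Conditions: BF3·OEt2 (0.5 equiv), dioxane, rt then 50 °C
Reagents that add atoms: none
Why: Friedel–Crafts C-prenylation at C3 (equivalent to C5) by the dimethylallyl cation is followed in the same acid by Markovnikov hydroalkoxylation of the prenyl alkene, in which the 4-hydroxyl, the only one never held in the hydrogen bond to the ketone, should close the ring, and isomeric or doubly annulated material is removed by chromatography at this cheap first stage.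

Step 2
Reactants: 4 1-(5,7-dihydroxy-2,2-dimethylchroman-6-yl)ethan-1-one
Product: 6 1-[5,7-bis(methoxymethoxy)-2,2-dimethylchroman-6-yl]ethan-1-one, via 7-O-MOM monoether 5 (not isolated)
Conditions: NaH (2.4 equiv), MOMCl (2.6 equiv), THF–DMF, 0 °C to rt
Reagents that add atoms: chloromethyl methyl ether (MOMCl), COCCl
Why: Williamson ether synthesis with a very reactive α-chloro ether caps the open 7-hydroxyl first and then the 5-hydroxyl, whose chelate is broken by full deprotonation with NaH, so that ring A carries no acidic or chelating group in later steps.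

Step 3
Reactants: 6 1-[5,7-bis(methoxymethoxy)-2,2-dimethylchroman-6-yl]ethan-1-one; 7 4-(benzyloxy)benzaldehyde
Product: 9 (E)-3-[4-(benzyloxy)phenyl]-1-[5,7-bis(methoxymethoxy)-2,2-dimethylchroman-6-yl]prop-2-en-1-one, via racemic aldol adduct 8 (not isolated)
Conditions: KOH, EtOH–H2O, rt
Reagents that add atoms: none
Why: In this Claisen–Schmidt condensation the methyl ketone is the only enolisable partner, MOM and benzyl ethers are inert to hydroxide, and E1cB loss of water from 8 gives the conjugated E enone as is usual for 2',6'-dialkoxyacetophenones.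

Step 4
Reactants: 9 (E)-3-[4-(benzyloxy)phenyl]-1-[5,7-bis(methoxymethoxy)-2,2-dimethylchroman-6-yl]prop-2-en-1-one
Product: 11 1-[5,7-bis(methoxymethoxy)-2,2-dimethylchroman-6-yl]-3-(4-hydroxyphenyl)propan-1-one, via saturated benzyl ether 10 (not isolated)
Conditions: H2 (1 atm), 10% Pd/C, EtOAc–EtOH, rt
Reagents that add atoms: none
Why: Catalytic hydrogenation saturates the enone alkene and hydrogenolysis then cleaves the aryl benzyl ether in the same flask, while the flanked, twisted aryl ketone and the MOM acetals should persist under neutral conditions at 1 atm.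

Step 5
Reactants: 11 1-[5,7-bis(methoxymethoxy)-2,2-dimethylchroman-6-yl]-3-(4-hydroxyphenyl)propan-1-one; 12 3-chloro-3-methylbut-1-yne
Product: 13 1-[5,7-bis(methoxymethoxy)-2,2-dimethylchroman-6-yl]-3-[4-(2-methylbut-3-yn-2-yloxy)phenyl]propan-1-one
Conditions: CuCl2·2H2O (1 mol %), DBU (1.3 equiv), MeCN, 0 °C to rt
Reagents that add atoms: none
Why: Copper-catalysed propargylic substitution (a copper acetylide loses chloride and the phenoxide attacks the tertiary carbon) meets a single phenol in 11, so no site selectivity is required, and the low temperature suppresses elimination and premature rearrangement.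

Step 6
Reactants: 13 1-[5,7-bis(methoxymethoxy)-2,2-dimethylchroman-6-yl]-3-[4-(2-methylbut-3-yn-2-yloxy)phenyl]propan-1-one
Product: 14 1-[5,7-bis(methoxymethoxy)-2,2-dimethylchroman-6-yl]-3-(2,2-dimethyl-2H-chromen-6-yl)propan-1-one
Conditions: Ph3PAuNTf2 (3 mol %), 4 Å molecular sieves, CH2Cl2 (0.05 mol/L), rt
Reagents that add atoms: none
Why: The cationic monovalent gold centre binds the terminal alkyne of 13, one of the two equivalent ring B carbons ortho to the ether oxygen attacks the terminal alkyne carbon in a Friedel–Crafts-type step, and rearomatisation followed by protodeauration of the vinylgold species releases 14 with the O1'–C2' bond never broken. The closest known reaction type is the gold- or platinum-catalysed intramolecular hydroarylation of aryl propargyl ethers to 2H-chromenes, which covers 1,1-dimethylpropargyl ethers of alkylphenols. The pyran ring closes in the 6-endo-dig mode, because 5-exo attack on the internal alkyne carbon would have to build a strained methylene-dihydrobenzofuran next to the quaternary carbon, and the gem-dimethyl group (Thorpe–Ingold effect) folds the chain towards the arene. No stereocentre is formed, and regiochemistry is no issue because the para substituent makes both ortho positions the same. The step needs cyclisation to outrun ionisation of the tertiary propargylic C–O bond and alkyne hydration, which a halide-free, weakly oxophilic catalyst at room temperature, molecular sieves and the absence of free phenols (no acid release, no O,O-chelation of the metal by a hydroxy ketone) should secure better than PtCl4 would on the free diol. It also needs ring B to win over C8 of ring A, which stays electron-rich, and here the intramolecular six-membered closure in dilute solution is relied on.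

Step 7
Reactants: 14 1-[5,7-bis(methoxymethoxy)-2,2-dimethylchroman-6-yl]-3-(2,2-dimethyl-2H-chromen-6-yl)propan-1-one
Product: 16 1-(5,7-dihydroxy-2,2-dimethylchroman-6-yl)-3-(2,2-dimethylchroman-6-yl)propan-1-one, via bis-MOM bischroman 15 (not isolated)
Conditions: H2 (1 atm), 10% Pd/C, MeOH–EtOAc, rt; filter; then conc. HCl (cat.), MeOH, 45 °C
Reagents that add atoms: none
Why: Catalytic hydrogenation of the cis-disubstituted, styrene-type C3'–C4' alkene is fast at 1 atm and should leave the aryl ketone alone, and acid-catalysed acetal exchange with methanol then removes both MOM groups under conditions too mild to open either tertiary chroman ether.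

Compound list
1 | 2',4',6'-trihydroxyacetophenone (phloroacetophenone) | CC(=O)c1c(O)cc(O)cc1O | starting material
2 | 2-methylbut-3-en-2-ol | CC(C)(O)C=C | starting material
3 | 1-[2,4,6-trihydroxy-3-(3-methylbut-2-en-1-yl)phenyl]ethan-1-one | CC(=O)c1c(O)cc(O)c(CC=C(C)C)c1O | intermediate
4 | 1-(5,7-dihydroxy-2,2-dimethylchroman-6-yl)ethan-1-one | CC(=O)c1c(O)cc2c(c1O)CCC(C)(C)O2 | intermediate
5 | 1-[5-hydroxy-7-(methoxymethoxy)-2,2-dimethylchroman-6-yl]ethan-1-one | CC(=O)c1c(OCOC)cc2c(c1O)CCC(C)(C)O2 | intermediate
6 | 1-[5,7-bis(methoxymethoxy)-2,2-dimethylchroman-6-yl]ethan-1-one | CC(=O)c1c(OCOC)cc2c(c1OCOC)CCC(C)(C)O2 | intermediate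
7 | 4-(benzyloxy)benzaldehyde | O=Cc1ccc(OCc2ccccc2)cc1 | starting material
8 | 3-[4-(benzyloxy)phenyl]-1-[5,7-bis(methoxymethoxy)-2,2-dimethylchroman-6-yl]-3-hydroxypropan-1-one (racemic) | OC(CC(=O)c1c(OCOC)cc2c(c1OCOC)CCC(C)(C)O2)c1ccc(OCc2ccccc2)cc1 | intermediate
9 | (E)-3-[4-(benzyloxy)phenyl]-1-[5,7-bis(methoxymethoxy)-2,2-dimethylchroman-6-yl]prop-2-en-1-one | O=C(/C=C/c1ccc(OCc2ccccc2)cc1)c1c(OCOC)cc2c(c1OCOC)CCC(C)(C)O2 | intermediate
10 | 3-[4-(benzyloxy)phenyl]-1-[5,7-bis(methoxymethoxy)-2,2-dimethylchroman-6-yl]propan-1-one | O=C(CCc1ccc(OCc2ccccc2)cc1)c1c(OCOC)cc2c(c1OCOC)CCC(C)(C)O2 | intermediate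
11 | 1-[5,7-bis(methoxymethoxy)-2,2-dimethylchroman-6-yl]-3-(4-hydroxyphenyl)propan-1-one | O=C(CCc1ccc(O)cc1)c1c(OCOC)cc2c(c1OCOC)CCC(C)(C)O2 | intermediate
12 | 3-chloro-3-methylbut-1-yne | C#CC(C)(C)Cl | starting material
13 | 1-[5,7-bis(methoxymethoxy)-2,2-dimethylchroman-6-yl]-3-[4-(2-methylbut-3-yn-2-yloxy)phenyl]propan-1-one (key-step precursor, bis-MOM form) | C#CC(C)(C)Oc1ccc(CCC(=O)c2c(OCOC)cc3c(c2OCOC)CCC(C)(C)O3)cc1 | intermediate
14 | 1-[5,7-bis(methoxymethoxy)-2,2-dimethylchroman-6-yl]-3-(2,2-dimethyl-2H-chromen-6-yl)propan-1-one (key-step product, bis-MOM form) | CC1(C)C=Cc2cc(CCC(=O)c3c(OCOC)cc4c(c3OCOC)CCC(C)(C)O4)ccc2O1 | intermediate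
15 | 1-[5,7-bis(methoxymethoxy)-2,2-dimethylchroman-6-yl]-3-(2,2-dimethylchroman-6-yl)propan-1-one | CC1(C)CCc2cc(CCC(=O)c3c(OCOC)cc4c(c3OCOC)CCC(C)(C)O4)ccc2O1 | intermediate
16 | 1-(5,7-dihydroxy-2,2-dimethylchroman-6-yl)-3-(2,2-dimethylchroman-6-yl)propan-1-one | CC1(C)CCc2cc(CCC(=O)c3c(O)cc4c(c3O)CCC(C)(C)O4)ccc2O1 | target

Total step count: 7
Longest linear sequence: 7 steps (1 to 16)

Steps most likely to fail

**Step 6** is the first risk.
- The likeliest failure is ionisation of the tertiary propargylic C–O bond on the metal, with loss of the C5 unit.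
- Next in likelihood are alkyne hydration by adventitious water and acid-type oligomerisation of the electron-rich chromene.
- The fallback drops the π-acid and sets out from 13.
- Heating in N,N-diethylaniline at about 190 °C starts an aromatic propargyl Claisen rearrangement. Its dienone tautomerises to 1-[5,7-bis(methoxymethoxy)-2,2-dimethylchroman-6-yl]-3-[4-hydroxy-3-(3-methylbuta-1,2-dien-1-yl)phenyl]propan-1-one F1.
- A 1,5-hydrogen shift gives the ortho-quinone methide F2, and oxa-6π electrocyclisation comes back to the route at 14.
- The same C4a'–C4' bond is made, the equivalence of the two ortho carbons still holds, and the basic medium protects the MOM acetals.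

**Step 1** is the second risk.
- The failure modes are poor site selectivity in the ring closure (a ketone-flanking hydroxyl closing in place of the 4-hydroxyl) and a second annulation at the remaining ring carbon.
- The fallback sets out from 2 and introduces the acetyl group last.
- 2 is condensed under the same acid with an excess of phloroglucinol F3, whose three ring positions are equivalent, to give 2,2-dimethylchroman-5,7-diol F4.
- MOMCl and iPr2NEt in CH2Cl2 give 5,7-bis(methoxymethoxy)-2,2-dimethylchroman F5.
- Directed ortho-metalation with n-BuLi in THF at 0 °C removes the C6 proton, the only one flanked by two lithium-chelating MOM-oxy groups. This gives 6-lithio-5,7-bis(methoxymethoxy)-2,2-dimethylchroman F6.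
- F6 is acetylated with N-methoxy-N-methylacetamide (Weinreb ketone synthesis) and quenched with water.
- This comes back to the route at 6 and bypasses 4 and 5.

**Step 5** is the third risk.
- The failure mode is dehydrochlorination of the tertiary chloride outrunning etherification of a non-activated phenol, so that conversion stalls.
- The fallback sets out from 6 and 12 and installs the ether before the carbon chain is assembled.
- The more acidic 4-hydroxybenzaldehyde F7 is propargylated with 12 (CuCl2·2H2O, DBU, MeCN) to give 4-(2-methylbut-3-yn-2-yloxy)benzaldehyde F8.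
- Claisen–Schmidt condensation of F8 with 6 gives (E)-1-[5,7-bis(methoxymethoxy)-2,2-dimethylchroman-6-yl]-3-[4-(2-methylbut-3-yn-2-yloxy)phenyl]prop-2-en-1-one F9.
- Conjugate reduction of the s-cis enone with catecholborane in THF at rt follows. Uncatalysed hydroboration of the alkyne needs heating, so the alkyne should survive.
- Aqueous work-up comes back to the route at 13.

Further compounds
F1 | step 6 | 1-[5,7-bis(methoxymethoxy)-2,2-dimethylchroman-6-yl]-3-[4-hydroxy-3-(3-methylbuta-1,2-dien-1-yl)phenyl]propan-1-one | CC(C)=C=Cc1cc(CCC(=O)c2c(OCOC)cc3c(c2OCOC)CCC(C)(C)O3)ccc1O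
F2 | step 6 | ortho-quinone methide, 4-{3-[5,7-bis(methoxymethoxy)-2,2-dimethylchroman-6-yl]-3-oxopropyl}-6-(3-methylbut-2-en-1-ylidene)cyclohexa-2,4-dien-1-one, butenyl chain syn to the carbonyl | CC(C)=C/C=C1/C=C(CCC(=O)c2c(OCOC)cc3c(c2OCOC)CCC(C)(C)O3)C=CC1=O
F3 | step 1 | phloroglucinol (purchased) | Oc1cc(O)cc(O)c1
F4 | step 1 | 2,2-dimethylchroman-5,7-diol | CC1(C)CCc2c(O)cc(O)cc2O1
F5 | step 1 | 5,7-bis(methoxymethoxy)-2,2-dimethylchroman | COCOc1cc(OCOC)c2c(c1)OC(C)(C)CC2
F6 | step 1 | 6-lithio-5,7-bis(methoxymethoxy)-2,2-dimethylchroman | [Li]c1c(OCOC)cc2c(c1OCOC)CCC(C)(C)O2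
F7 | step 5 | 4-hydroxybenzaldehyde (purchased) | O=Cc1ccc(O)cc1
F8 | step 5 | 4-(2-methylbut-3-yn-2-yloxy)benzaldehyde | C#CC(C)(C)Oc1ccc(C=O)cc1
F9 | step 5 | (E)-1-[5,7-bis(methoxymethoxy)-2,2-dimethylchroman-6-yl]-3-[4-(2-methylbut-3-yn-2-yloxy)phenyl]prop-2-en-1-one | C#CC(C)(C)Oc1ccc(/C=C/C(=O)c2c(OCOC)cc3c(c2OCOC)CCC(C)(C)O3)cc1
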